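**Retrosynthetic overview**
- Sauriol B ⇒ C2-symmetric bis-syringyl lignan. The last step makes the C5–O bond of ring A by oxygen-atom transfer to a methoxy-bearing ring carbon, and the old C5–OMe leaves as MeOH. The two rings are homotopic and all four OMe sites are equivalent, so one hit at any site gives the target.
- Bis-syringyl lignan ⇒ (E,E)-1,4-diaryl-2,3-dimethylbutadiene. One twofold catalytic asymmetric hydrogenation sets C8 and C8' together.
- Diene ⇒ 2 × 4-bromo-2,6-dimethoxyphenol + 2,3-dimethylbutadiene, by a twofold Heck arylation (C1–C7 and C1'–C7').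
- No ring is formed. Rings A and B are both bought in the bromophenol, no protecting groups are used, and the air-sensitive catechol appears only in the last flask.

Assumption: the SMILES is read as (8R,8'R) (lignan numbering, unprimed = catechol ring A); the facial sense of the iridium catalyst is carried over from (E)-1,2-diphenylpropene, and the (R)-ligand is used instead if a first run shows the (S,S) series.

**Step 1**
Reactants: 1 4-bromo-2,6-dimethoxyphenol (2.3 equiv); 2 2,3-dimethylbuta-1,3-diene (1.0 equiv)
Product: 4 4,4'-[(1E,3E)-2,3-dimethylbuta-1,3-diene-1,4-diyl]bis(2,6-dimethoxyphenol), via monoaryl diene 3 (not isolated)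
Conditions: Pd(OAc)2 (5 mol%), P(o-tol)3 (12 mol%), NaOAc (3 equiv), Bu4NBr (0.2 equiv), BHT (1 mol%), DMA, 120 °C, sealed tube, 36 h; crystallise
Reagents that add atoms: none
Why: Twofold Mizoroki–Heck reaction: Pd(OAc)2/P(o-tol)3 is the classical system for donor-substituted bromophenols, the arylpalladium adds to the unsubstituted CH2 terminus of the diene, and loss of a benzylic hydrogen from the allylpalladium intermediate gives the aryl-conjugated E-alkene (aryl anti to the larger alkenyl group), once at each end.

**Step 2**
Reactants: 4 4,4'-[(1E,3E)-2,3-dimethylbuta-1,3-diene-1,4-diyl]bis(2,6-dimethoxyphenol)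
Product: 6 4,4'-[(2R,3R)-2,3-dimethylbutane-1,4-diyl]bis(2,6-dimethoxyphenol), via half-reduced alkene 5 (not isolated)
Conditions: [Ir(cod)(L)]B[3,5-(CF3)2C6H3]4 (2 mol%; L = (S)-4-tert-butyl-2-[2-(di-o-tolylphosphanyl)phenyl]-4,5-dihydrooxazole), H2 (50 bar), CH2Cl2, 25 °C, 16 h; recrystallise
Reagents that add atoms: none
Why: Pfaltz-type asymmetric hydrogenation of unfunctionalised E-trisubstituted aryl alkenes: each C=C of 4 is a close analogue of (E)-1,2-diphenylpropene, which this (S)-ligand complex is reported to reduce to the (R)-alkane in about 97–99% ee, so catalyst control should set C8 and then C8' both R, the twofold reduction raises the ee of the C2 isomer (Horeau effect), and the few percent of meso isomer is removed by crystallisation.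

**Step 3**
Reactants: 6 4,4'-[(2R,3R)-2,3-dimethylbutane-1,4-diyl]bis(2,6-dimethoxyphenol)
Product: 8 sauriol B, via o-quinone 7 (not isolated)
Conditions: 2-IC6H4SO3Na (5 mol%), 2KHSO5·KHSO4·K2SO4 (0.35 equiv = 0.7 equiv KHSO5), K2CO3 (1.1 equiv), Bu4NHSO4 (10 mol%), Na2SO4, EtOAc, 40 °C; then 0 °C, aq. Na2S2O4; 8 taken into aq. Na2B4O7 and released with acid, recovered 6 recycled
Reagents that add atoms: potassium peroxymonosulfate KHSO5, [K+].[O-]S(=O)(=O)OO
Why: Proposed new method: symmetry-breaking ipso-oxygenation of an aryl C–OMe bond under pentavalent-iodine catalysis – 2-iodoxybenzenesulfonate, made in the flask from 2-IC6H4SO3Na and KHSO5, binds one syringyl OH by ligand exchange and hands its oxo oxygen intramolecularly ([2,3]-type shift) to the adjacent methoxy-bearing carbon to forge the new C5–O bond, the resulting o-quinone hemiketal expels MeOH to give 7, KHSO5 re-oxidises the trivalent iodine, the inner-sphere delivery avoids a free phenoxenium ion and hence the p-quinone methide, limiting KHSO5 keeps the homotopic second ring largely untouched, and Na2S2O4 reduces 7 to the catechol without touching C8/C8'; closest known reaction types: stoichiometric 2-iodoxybenzoic acid (IBX) oxidative demethylation of 2-methoxyphenols and the 2-iodoxybenzenesulfonate/KHSO5-catalysed oxidation of phenols to o-quinones at an ortho C–H, to my knowledge neither shown catalytically at C–OMe, on a 2,6-dimethoxyphenol lignan, or as a desymmetrisation.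

**Compound list**
1 | 4-bromo-2,6-dimethoxyphenol | COc1cc(Br)cc(OC)c1O | starting material
2 | 2,3-dimethylbuta-1,3-diene | C=C(C)C(C)=C | starting material
3 | 4-[(1E)-2,3-dimethylbuta-1,3-dien-1-yl]-2,6-dimethoxyphenol | COc1cc(/C=C(C)/C(C)=C)cc(OC)c1O | intermediate
4 | 4,4'-[(1E,3E)-2,3-dimethylbuta-1,3-diene-1,4-diyl]bis(2,6-dimethoxyphenol) | COc1cc(/C=C(C)/C(C)=C/c2cc(OC)c(O)c(OC)c2)cc(OC)c1O | intermediate
5 | 4-[(1E,3R)-4-(4-hydroxy-3,5-dimethoxyphenyl)-2,3-dimethylbut-1-en-1-yl]-2,6-dimethoxyphenol | COc1cc(C[C@@H](C)/C(C)=C/c2cc(OC)c(O)c(OC)c2)cc(OC)c1O | intermediate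
6 | 4,4'-[(2R,3R)-2,3-dimethylbutane-1,4-diyl]bis(2,6-dimethoxyphenol) | COc1cc(C[C@@H](C)[C@H](C)Cc2cc(OC)c(O)c(OC)c2)cc(OC)c1O | intermediate
7 | 5-[(2R,3R)-4-(4-hydroxy-3,5-dimethoxyphenyl)-2,3-dimethylbutyl]-3-methoxycyclohexa-3,5-diene-1,2-dione | COC1=CC(C[C@@H](C)[C@H](C)Cc2cc(OC)c(O)c(OC)c2)=CC(=O)C1=O | intermediate
8 | sauriol B, 5-[(2R,3R)-4-(4-hydroxy-3,5-dimethoxyphenyl)-2,3-dimethylbutyl]-3-methoxybenzene-1,2-diol | COc1cc(C[C@@H](C)[C@H](C)Cc2cc(OC)c(O)c(OC)c2)cc(O)c1O | target

**Totals**
- Total step count: 3.
- Longest linear sequence: 3.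
- Estimated yields (my estimates, not literature values): step 1 50–60%; step 2 85–90%; step 3 40–45% per pass, 75–80% based on recovered 6.

**Three steps most likely to fail**

Step 3 (the new step).
- Risks: KHSO5 or the trivalent-iodine form may oxidise the phenol by an outer-sphere path to a p-quinone methide, giving a cyclolignan or benzylic oxygenation. Compound 7 may tautomerise before it is reduced.
- Ceiling: the yield per pass cannot exceed the statistical limit. At 0.7 equiv KHSO5 the calculation gives 45% of 8, 42% of 6 returned and 12% doubly oxidised.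
- Fallback, known chemistry: it sets out from 6 and comes back at 8 without passing 7. Instead of making the C5–O bond, it cleaves the O–CH3 bond next to the free OH with AlCl3 (1.1 equiv) and pyridine (4.5 equiv) in refluxing CH2Cl2. This is the chelation-controlled method that turns syringaldehyde into 5-hydroxyvanillin. The aluminium catecholate formed resists a second cleavage in the same ring, unreacted 6 is recycled, and this fallback makes no new compound F0.

Step 1.
- Risks: oxidative addition of the electron-rich bromophenol may be slow. The allylpalladium intermediate may lose a methyl hydrogen instead of a benzylic one, giving skipped 2-benzyl dienes that would erode the selectivity of step 2. Compound 2 may dimerise thermally.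
- Fallback, known chemistry with stereodefined alkenes: it sets out from 1 and comes back at 4. Sonogashira coupling of 1 with propyne (PdCl2(MeCN)2, XPhos, Cs2CO3, MeCN, 70 °C) gives 2,6-dimethoxy-4-(prop-1-yn-1-yl)phenol F1. Copper-catalysed syn-hydroboration (CuCl, NaOtBu, P(p-tol)3, B2pin2, MeOH, THF) places boron next to the methyl group and gives 2,6-dimethoxy-4-[(1Z)-2-(4,4,5,5-tetramethyl-1,3,2-dioxaborolan-2-yl)prop-1-en-1-yl]phenol F2. Oxidative homocoupling with retention (Pd(OAc)2, K2CO3, p-benzoquinone, THF/H2O) joins two units of it to 4.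

Step 2.
- Risks: the acidic iridium hydrides may protonate the electron-rich styrene units and cause cyclisation. The free phenols may slow the catalyst. A mismatched second reduction may raise the meso share.
- Fallback, known chemistry: it sets out from 4 and comes back at 6. Plain hydrogenation over Pd/C (H2 1 atm, EtOAc) gives 6 together with its enantiomer 4,4'-[(2S,3S)-2,3-dimethylbutane-1,4-diyl]bis(2,6-dimethoxyphenol) F3 and the meso isomer 4,4'-[(2R,3S)-2,3-dimethylbutane-1,4-diyl]bis(2,6-dimethoxyphenol) F4. The meso isomer is removed by crystallisation, and the enantiomers are separated by preparative chiral SFC on an amylose tris(3,5-dimethylphenylcarbamate) phase.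

**Further compounds**
F1 | step 1 | 2,6-dimethoxy-4-(prop-1-yn-1-yl)phenol | CC#Cc1cc(OC)c(O)c(OC)c1
F2 | step 1 | 2,6-dimethoxy-4-[(1Z)-2-(4,4,5,5-tetramethyl-1,3,2-dioxaborolan-2-yl)prop-1-en-1-yl]phenol | COc1cc(/C=C(C)/B2OC(C)(C)C(C)(C)O2)cc(OC)c1O
F3 | step 2 | 4,4'-[(2S,3S)-2,3-dimethylbutane-1,4-diyl]bis(2,6-dimethoxyphenol) | COc1cc(C[C@H](C)[C@@H](C)Cc2cc(OC)c(O)c(OC)c2)cc(OC)c1O
F4 | step 2 | 4,4'-[(2R,3S)-2,3-dimethylbutane-1,4-diyl]bis(2,6-dimethoxyphenol) (meso) | COc1cc(C[C@@H](C)[C@@H](C)Cc2cc(OC)c(O)c(OC)c2)cc(OC)c1O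
F0 | step 3 | none | none
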